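**Retrosynthetic overview**
- Last ring (the 1,5-benzodioxepine): cut C5–O7'' and C7–O6''. This gives a catechol chromone and a syn-5,6:7,8-diepoxy-tetrahydrochromone; two anti epoxide openings fix the all-trans array.
- Both oxiranes come from one operation on a chromone (5R,6R)-trans-5,6-dihydrodiol: hydroxyl-directed epoxidation of C7=C8, then Mitsunobu closure across C5–C6.
- The trans-dihydrodiol comes from dearomatising the benzo ring of a 6-hydroxychromone: 5,6-ortho-quinone, hydride reduction, catalytic kinetic resolution.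
- Both 4-pyranone rings come from Claisen C-acylation/cyclodehydration of o-hydroxyacetophenones with 3-arylpropanoyl chlorides.
- Ring order: the two pyranone rings, then the 7,8- and 5,6-oxiranes (one flask), then the dioxepine.

Assumption: locants follow 2-(2-phenylethyl)chromone numbering, plain for the tetrahydrochromone half and doubly primed for the aromatic chromone half; read this way the target SMILES is (5R,6S,7R,8S), with O7'' on C5 and O6'' on C7.

**Step 1**
Reactants: 1 2',5'-dihydroxyacetophenone; 2 3-(4-methoxyphenyl)propanoyl chloride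
Product: 4 6-hydroxy-2-[2-(4-methoxyphenyl)ethyl]-4H-chromen-4-one, via beta-diketone 3 (not isolated)
Conditions: LiN(SiMe3)2 (4.2 equiv), THF, −78 °C to rt; then conc. HCl, AcOH, 90 °C
Reagents that add atoms: none
Why: Crossed Claisen C-acylation of the ketone lithium enolate (polyanion of the free hydroxyacetophenone) by the acid chloride gives the o-hydroxyaryl beta-diketone, and acid-catalysed cyclodehydration closes the 4-pyranone ring (classical chromone synthesis), with no stereocentre formed.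

**Step 2**
Reactants: 4 6-hydroxy-2-[2-(4-methoxyphenyl)ethyl]-4H-chromen-4-one
Product: 5 2-[2-(4-methoxyphenyl)ethyl]-4H-chromene-4,5,6-trione (the 5,6-ortho-quinone)
Conditions: IBX (1.1 equiv), DMF, rt, dark
Reagents that add atoms: 2-iodoxybenzoic acid (IBX), O=C1OI(=O)(O)c2ccccc12
Why: Regioselective ortho-oxygenation of a phenol by IBX transfers oxygen from the aryloxy-iodine intermediate to the more nucleophilic ortho carbon (C5, the site that also wins in electrophilic substitution of 6-hydroxychromones, as C1 does in 2-naphthol) and then loses 2-iodobenzoic acid to give the ortho-quinone, with no stereocentre formed.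

**Step 3**
Reactants: 5 2-[2-(4-methoxyphenyl)ethyl]-4H-chromene-4,5,6-trione
Product: 6 rac-(5R,6R)-5,6-dihydroxy-2-[2-(4-methoxyphenyl)ethyl]-5,6-dihydro-4H-chromen-4-one (trans-dihydrodiol, C7=C8 kept)
Conditions: NaBH4 (10 equiv), EtOH, O2 stream, 0 °C to rt
Reagents that add atoms: none
Why: Borohydride 1,2-reduction of an arene ortho-quinone gives the trans-dihydrodiol, while oxygen re-oxidises any catechol formed by tautomerisation back to the quinone (the standard route to arene trans-dihydrodiols), so C5 and C6 are set trans but racemic.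

**Step 4**
Reactants: 6 rac-(5R,6R)-5,6-dihydroxy-2-[2-(4-methoxyphenyl)ethyl]-5,6-dihydro-4H-chromen-4-one
Product: 7 (5R,6R)-5,6-dihydroxy-2-[2-(4-methoxyphenyl)ethyl]-5,6-dihydro-4H-chromen-4-one
Conditions: Cu(OTf)2 (5 mol%), (R,R)-Ph-box [2,2'-(propane-2,2-diyl)bis((4R)-4-phenyl-4,5-dihydrooxazole)] (5 mol%), PhCOCl (0.55 equiv), K2CO3, CH2Cl2, 0 °C; recover unreacted diol
Reagents that add atoms: none
Why: Kinetic resolution by enantioselective monobenzoylation of a copper-chelated vicinal diol with a chiral bisoxazoline ligand acylates the (5S,6S)-diol and leaves the (5R,6R)-diol, whose C6 configuration controls every later stereocentre (the mirror-image ligand is used if the sense is found to be reversed on this substrate).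

**Step 5**
Reactants: 7 (5R,6R)-5,6-dihydroxy-2-[2-(4-methoxyphenyl)ethyl]-5,6-dihydro-4H-chromen-4-one
Product: 9 (5S,6S,7S,8S)-5,6:7,8-diepoxy-2-[2-(4-methoxyphenyl)ethyl]-5,6,7,8-tetrahydro-4H-chromen-4-one (both oxiranes on the same face), via anti-diol epoxide 8 (not isolated)
Conditions: mCPBA, NaHCO3, THF, 0 °C to rt; aq. Na2SO3/NaHCO3 wash; then PPh3, DIAD, THF, 0 °C to rt
Reagents that add atoms: meta-chloroperbenzoic acid (mCPBA), OOC(=O)c1cccc(Cl)c1
Why: Henbest-type hydroxyl-directed peracid epoxidation puts the 7,8-oxirane on the face of the allylic C6 hydroxyl (the anti-diol-epoxide mode of arene trans-dihydrodiols, setting C7 and C8), and Mitsunobu cyclodehydration then activates the vinylogous-benzylic C5 hydroxyl rather than the C6 hydroxyl flanked by the new oxirane, so the C6 oxygen displaces it with inversion and the second oxirane is forced onto the same face.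

**Step 6**
Reactants: 10 2'-hydroxy-4',5'-dimethoxyacetophenone; 11 3-phenylpropanoyl chloride
Product: 14 6,7-dihydroxy-2-(2-phenylethyl)-4H-chromen-4-one, via beta-diketone 12 (not isolated), via 6,7-dimethoxychromone 13 (not isolated)
Conditions: LiN(SiMe3)2 (3.2 equiv), THF, −78 °C to rt; then 48% aq. HBr, AcOH, reflux
Reagents that add atoms: none
Why: The same Claisen C-acylation and acid cyclodehydration as in step 1 build the chromone, and refluxing HBr in acetic acid also cleaves both aryl methyl ethers (SN2 demethylation) to unmask the catechol, with no stereocentre formed.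

**Step 7**
Reactants: 9 (5S,6S,7S,8S)-5,6:7,8-diepoxy-2-[2-(4-methoxyphenyl)ethyl]-5,6,7,8-tetrahydro-4H-chromen-4-one; 14 6,7-dihydroxy-2-(2-phenylethyl)-4H-chromen-4-one
Product: 16 (+)-4'-methoxyaquisinenone G (5R,6S,7R,8S), via C5 aryl ether epoxy alcohol 15 (not isolated)
Conditions: Cs2CO3 (0.3 equiv), DMF (0.01 M), 45 °C
Reagents that add atoms: none
Why: In this biomimetic double epoxide opening the more acidic 7''-phenoxide attacks the C5 oxirane terminus, which is activated by the ring oxygen through C4a=C8a, with inversion (trans-diaxial, Fürst–Plattner), and the axial aryl ether then lets the 6''-phenol close the seven-membered ring by 7-exo anti opening of the 7,8-oxirane at C7, giving 5R,6S,7R,8S.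

**Compound list**
1 | 2',5'-dihydroxyacetophenone | CC(=O)c1cc(O)ccc1O | starting material
2 | 3-(4-methoxyphenyl)propanoyl chloride | COc1ccc(CCC(Cl)=O)cc1 | starting material
3 | 1-(2,5-dihydroxyphenyl)-5-(4-methoxyphenyl)pentane-1,3-dione | COc1ccc(CCC(=O)CC(=O)c2cc(O)ccc2O)cc1 | intermediate
4 | 6-hydroxy-2-[2-(4-methoxyphenyl)ethyl]-4H-chromen-4-one | COc1ccc(CCc2cc(=O)c3cc(O)ccc3o2)cc1 | intermediate
5 | 2-[2-(4-methoxyphenyl)ethyl]-4H-chromene-4,5,6-trione | COc1ccc(CCc2cc(=O)c3c(o2)C=CC(=O)C3=O)cc1 | intermediate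
6 | rac-(5R,6R)-5,6-dihydroxy-2-[2-(4-methoxyphenyl)ethyl]-5,6-dihydro-4H-chromen-4-one (racemic trans-diol; one enantiomer drawn) | COc1ccc(CCc2cc(=O)c3c(o2)C=C[C@@H](O)[C@@H]3O)cc1 | intermediate
7 | (5R,6R)-5,6-dihydroxy-2-[2-(4-methoxyphenyl)ethyl]-5,6-dihydro-4H-chromen-4-one | COc1ccc(CCc2cc(=O)c3c(o2)C=C[C@@H](O)[C@@H]3O)cc1 | intermediate
8 | (5R,6S,7S,8S)-7,8-epoxy-5,6-dihydroxy-2-[2-(4-methoxyphenyl)ethyl]-5,6,7,8-tetrahydro-4H-chromen-4-one (oxirane cis to 6-OH, trans to 5-OH) | COc1ccc(CCc2cc(=O)c3c(o2)[C@H]4O[C@H]4[C@@H](O)[C@@H]3O)cc1 | intermediate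
9 | (5S,6S,7S,8S)-5,6:7,8-diepoxy-2-[2-(4-methoxyphenyl)ethyl]-5,6,7,8-tetrahydro-4H-chromen-4-one | COc1ccc(CCc2cc(=O)c3c(o2)[C@H]4O[C@H]4[C@H]5O[C@H]53)cc1 | intermediate
10 | 2'-hydroxy-4',5'-dimethoxyacetophenone | CC(=O)c1cc(OC)c(OC)cc1O | starting material
11 | 3-phenylpropanoyl chloride | ClC(=O)CCc1ccccc1 | starting material
12 | 1-(2-hydroxy-4,5-dimethoxyphenyl)-5-phenylpentane-1,3-dione | COc1cc(O)c(cc1OC)C(=O)CC(=O)CCc1ccccc1 | intermediate
13 | 6,7-dimethoxy-2-(2-phenylethyl)-4H-chromen-4-one | COc1cc2oc(CCc3ccccc3)cc(=O)c2cc1OC | intermediate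
14 | 6,7-dihydroxy-2-(2-phenylethyl)-4H-chromen-4-one | O=c1cc(CCc2ccccc2)oc2cc(O)c(O)cc12 | intermediate
15 | (5R,6S,7S,8S)-7,8-epoxy-6-hydroxy-5-{[6-hydroxy-4-oxo-2-(2-phenylethyl)-4H-chromen-7-yl]oxy}-2-[2-(4-methoxyphenyl)ethyl]-5,6,7,8-tetrahydro-4H-chromen-4-one | COc1ccc(CCc2cc(=O)c3c(o2)[C@H]4O[C@H]4[C@@H](O)[C@@H]3Oc6cc7oc(CCc8ccccc8)cc(=O)c7cc6O)cc1 | intermediate
16 | (+)-4'-methoxyaquisinenone G, (5R,6S,7R,8S) | COc1ccc(CCc2cc(=O)c3c(o2)[C@@H](O)[C@@H]2Oc4cc5c(=O)cc(CCc6ccccc6)oc5cc4O[C@H]3[C@@H]2O)cc1 | target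

**Step count and risks**
Total step count: 7. Longest linear sequence: 6 (steps 1, 2, 3, 4, 5, 7). The three steps most likely to fail are steps 5, 7 and 4.

Step 5 can fail through poor facial control on the deactivated C7=C8 bond, or through loss of the acid-labile syn-dioxide. The fallback inverts the order of events and avoids the dioxide. It sets out from 7: Mitsunobu dehydration (PPh3, DIAD, THF, 0 °C) gives the arene oxide (5S,6R)-5,6-epoxy-2-[2-(4-methoxyphenyl)ethyl]-5,6-dihydro-4H-chromen-4-one F3. The 7''-phenoxide of 14 (Cs2CO3 cat., DMF, 0 °C) opens F3 at C5 to the trans adduct (5R,6R)-6-hydroxy-5-{[6-hydroxy-4-oxo-2-(2-phenylethyl)-4H-chromen-7-yl]oxy}-2-[2-(4-methoxyphenyl)ethyl]-5,6-dihydro-4H-chromen-4-one F4. Buffered mCPBA epoxidation of F4, directed by its single allylic C6 hydroxyl, gives 15, where the route is rejoined; 15 closes to 16 under the conditions of step 7.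

Step 7 can fail through attack at C8, attack by the 6''-oxygen, or oligomerisation. The fallback makes the two C–O bonds one at a time with a differentiated nucleophile. It sets out from 14: TBSCl/imidazole in DMF gives 6,7-bis(tert-butyldimethylsilyloxy)-2-(2-phenylethyl)-4H-chromen-4-one F5. K2CO3 in MeOH at 0 °C cleaves the silyl ether of the more acidic 7-phenol to give 6-(tert-butyldimethylsilyloxy)-7-hydroxy-2-(2-phenylethyl)-4H-chromen-4-one F6. F6 is joined to 9 under Lewis-acid control (Sc(OTf)3 cat., CH2Cl2, −40 °C), which opens only the cation-stabilised C5 terminus anti, to give the silyl-protected C5 ether (5R,6S,7S,8S)-5-{[6-(tert-butyldimethylsilyloxy)-4-oxo-2-(2-phenylethyl)-4H-chromen-7-yl]oxy}-7,8-epoxy-6-hydroxy-2-[2-(4-methoxyphenyl)ethyl]-5,6,7,8-tetrahydro-4H-chromen-4-one F7. Bu4NF in THF then frees the 6''-phenoxide, which closes the ring at C7, and the route is rejoined at 16.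

Step 4 can fail through a low selectivity factor on this diol. The fallback is a classical resolution with a stoichiometric auxiliary. It sets out from 6: (−)-menthyloxyacetyl chloride and pyridine in CH2Cl2 at 0 °C give two diastereomeric bis-esters, (5R,6R)-2-[2-(4-methoxyphenyl)ethyl]-4-oxo-5,6-dihydro-4H-chromene-5,6-diyl bis{[(1R,2S,5R)-menthyl]oxyacetate} F1 and its (5S,6S)-configured diastereomer (5S,6S)-2-[2-(4-methoxyphenyl)ethyl]-4-oxo-5,6-dihydro-4H-chromene-5,6-diyl bis{[(1R,2S,5R)-menthyl]oxyacetate} F2. These are separated by chromatography or crystallisation. NaOMe (cat.) in MeOH at 0 °C cleaves F1 to 7, where the route is rejoined.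

**Further compounds**
F1 | step 4 | (5R,6R)-2-[2-(4-methoxyphenyl)ethyl]-4-oxo-5,6-dihydro-4H-chromene-5,6-diyl bis{[(1R,2S,5R)-menthyl]oxyacetate} | COc1ccc(CCc2cc(=O)c3c(o2)C=C[C@@H](OC(=O)CO[C@@H]4C[C@H](C)CC[C@H]4C(C)C)[C@@H]3OC(=O)CO[C@@H]5C[C@H](C)CC[C@H]5C(C)C)cc1
F2 | step 4 | (5S,6S)-2-[2-(4-methoxyphenyl)ethyl]-4-oxo-5,6-dihydro-4H-chromene-5,6-diyl bis{[(1R,2S,5R)-menthyl]oxyacetate} | COc1ccc(CCc2cc(=O)c3c(o2)C=C[C@H](OC(=O)CO[C@@H]4C[C@H](C)CC[C@H]4C(C)C)[C@H]3OC(=O)CO[C@@H]5C[C@H](C)CC[C@H]5C(C)C)cc1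
F3 | step 5 | (5S,6R)-5,6-epoxy-2-[2-(4-methoxyphenyl)ethyl]-5,6-dihydro-4H-chromen-4-one | COc1ccc(CCc2cc(=O)c3c(o2)C=C[C@H]4O[C@H]43)cc1
F4 | step 5 | (5R,6R)-6-hydroxy-5-{[6-hydroxy-4-oxo-2-(2-phenylethyl)-4H-chromen-7-yl]oxy}-2-[2-(4-methoxyphenyl)ethyl]-5,6-dihydro-4H-chromen-4-one | COc1ccc(CCc2cc(=O)c3c(o2)C=C[C@@H](O)[C@@H]3Oc6cc7oc(CCc8ccccc8)cc(=O)c7cc6O)cc1
F5 | step 7 | 6,7-bis(tert-butyldimethylsilyloxy)-2-(2-phenylethyl)-4H-chromen-4-one | CC(C)(C)[Si](C)(C)Oc1cc2oc(CCc3ccccc3)cc(=O)c2cc1O[Si](C)(C)C(C)(C)C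
F6 | step 7 | 6-(tert-butyldimethylsilyloxy)-7-hydroxy-2-(2-phenylethyl)-4H-chromen-4-one | CC(C)(C)[Si](C)(C)Oc1cc2c(=O)cc(CCc3ccccc3)oc2cc1O
F7 | step 7 | (5R,6S,7S,8S)-5-{[6-(tert-butyldimethylsilyloxy)-4-oxo-2-(2-phenylethyl)-4H-chromen-7-yl]oxy}-7,8-epoxy-6-hydroxy-2-[2-(4-methoxyphenyl)ethyl]-5,6,7,8-tetrahydro-4H-chromen-4-one | COc1ccc(CCc2cc(=O)c3c(o2)[C@H]4O[C@H]4[C@@H](O)[C@@H]3Oc6cc7oc(CCc8ccccc8)cc(=O)c7cc6O[Si](C)(C)C(C)(C)C)cc1
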